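Readings and results stem from a simulated flask with constants of no real substance, and the scatter is random.

At 20 h someone must choose what to do with this flask, and the choice depends on whether its stop is a balance or the end of J.

| flask | L | J | remark | time |
|---|---|---|---|---|
| Thursday's | 0.10 M | 0.080 M | the very flask that is asked about, followed so far |  |
| Wednesday's | 0.15 M | 0.080 M | run made earlier |  |
| flask | 0.10 M | 0.0800 M |  | 20 h |

Thursday's run (percent of the L charged): time / h: Q / % = 3.00: 26.5; 6.00: 25.6; 10.0: 25.3; 12.0: 26.1

Wednesday's run (percent of the L charged): time / min: Q / % = 15.0: 14.6; 30.0: 20.9; 50.0: 19.9; 60.0: 21.4

(readings scatter by 1 percentage point)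

- beta: at 20 h add J, 50.0% of the amount charged, then wait 20 h
- epsilon: at 20 h take out 90% of the Q then present, then wait 20 h
- eta: change nothing and wait 20 h more
- gamma: at 20 h add L, 50.0% of the amount charged, then wait 20 h

- Q, in percent of the L first charged, at 20 h
- the option that brings most further Q ("none" if no option brings more than 2 percentage points) (beta / epsilon / eta / gamma / none)
- Q present, with what was taken out counted in, in percent of the L first charged, after eta
- Q present, with what was taken out counted in, in percent of the L first charged, after gamma

- what is taken out of Q is counted as made
- additions bring no volume worth counting

In Wednesday's run the gap to the plateau of 20.7% shows a half-life of about 8.54 min. By that yardstick, 20 h is about 141 half-lives, and Thursday's readings stay flat near 25.9%. So two chemists agree that this flask has stopped, but they disagree about why.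

The first holds that it is a balance with a second product. Her ratio, Q squared over L times J, reads 0.167 on Thursday and 0.166 on Wednesday, so taking out Q or adding L should bring more.

I hold the second view. J, the limiting reagent, is shared between L and a loss of its own, and Q stops when J has gone. The share of the J charge that became Q reads 32.3% on Thursday and 38.9% on Wednesday, which is larger with more L.

If J's odds of reaching Q grow in step with L, one number describes the competition at a J charge of 0.0800 M: the even-split level, the amount of L, counted in this flask's L charges, at which that J divides equally between Q and loss. Thursday gives 2.09 and Wednesday 2.36, readings with their scatter, and I take 2.23.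

So I commit to 25.9% now, after eta and after gamma, and to no gain from epsilon, since none of these supplies J. In beta, 74.1% of the L charge meets new J, of which 25.0% should become Q, a gain of 10 percentage points.

The forecast, saying “This looks like equilibrium, not a slow reaction”, gave 25.9% now, 25.9% after eta and 31.1% after gamma, and chose epsilon.

The flask gives 25.7% now, and beta is best.

    L + J → Q (k = 0.303 M⁻¹ min⁻¹)
    2 J → X (k = 0.817 M⁻¹ min⁻¹)
    J → G (k = 0.00767 min⁻¹)

At 20.0 h, 0% of the charged J and 74.3% of the charged L stand free. Eta and gamma both end at 25.7%, and epsilon gains 0 points, while beta gains 15 points, where I reckoned 10 points. The balance view serves for this flask left untouched, which still shows 25.7% at 200 h. A neighbour flask holds this flask's J and 0.40 M of L, which is 4.00 of this flask's L charges. The even-split level gives 64.3% of its J as Q, or 12.9% of its L, and that neighbour flask gives 12.8%.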